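The cyclodecene ring (germacrane numbering: C1=C10 olefin, C3 angelate, C4–C5 oxirane ring, C6 acetate, C7 isopropyl) is opened at C6–C7. The key step exploits the fact that the C6 carbinol and the C7 isopropyl branch are a masked homoallylic alcohol lying next to the oxirane: an acyclic farnesane carrying a C6 aldehyde on the trans-oxirane and a 2-methylallyl chloride terminus (C7, C11, C12) is closed by palladium-catalysed, diethylzinc-mediated umpolung allylation, which forms the ten-membered carbocycle and both stereocentres C6 and C7 in one operation. Hydrogenation of the isopropenyl group and acetylation finish. The precursor comes from geranyl chloride and a C5 enal; C3 is set by CBS reduction, C4/C5 by Sharpless epoxidation.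

Key step: step 9

Remark: atom labels C1–C15 follow germacrane numbering of the target throughout; the chlorine-bearing carbon of 12 and 13 is left as both epimers because step 9 erases it; 1, 2 and 7 are taken as commercial.

Step 1
Reactants: 1 geranyl chloride; 2 (2E)-4-acetoxy-2-methylbut-2-enal
Product: 4 racemic (2E,6E)-4-hydroxy-3,7,11-trimethyldodeca-2,6,10-trien-1-yl acetate, via geranylbarium chloride 3 (not isolated)
Conditions: Ba (from BaI2, lithium biphenylide), THF, −78 °C, 1; then 2, −78 °C; aq NH4Cl
Reagents that add atoms: none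
Why: Alpha-selective, geometry-retentive carbonyl addition of an allylbarium reagent: 3 should attack the aldehyde through its unsubstituted CH2 carbon with the 2E olefin intact, the aldehyde reacting far faster than the acetate at −78 °C; the new carbinol centre forms racemic and is set in steps 2 and 3.

Step 2
Reactants: 4 racemic (2E,6E)-4-hydroxy-3,7,11-trimethyldodeca-2,6,10-trien-1-yl acetate
Product: 5 (2E,6E)-3,7,11-trimethyl-4-oxododeca-2,6,10-trien-1-yl acetate
Conditions: MnO2 (activated, excess), CH2Cl2, 23 °C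
Reagents that add atoms: none
Why: Neutral MnO2 oxidation of the secondary allylic alcohol should give the enone without drawing the skipped C6=C7 olefin into conjugation, and removes the racemic centre.

Step 3
Reactants: 5 (2E,6E)-3,7,11-trimethyl-4-oxododeca-2,6,10-trien-1-yl acetate
Product: 6 (2E,4S,6E)-4-hydroxy-3,7,11-trimethyldodeca-2,6,10-trien-1-yl acetate
Conditions: (R)-2-methyl-CBS-oxazaborolidine (0.2 equiv), catecholborane, toluene, −78 °C; aq NaOH
Reagents that add atoms: none
Why: Corey–Bakshi–Shibata reduction: with the alpha-branched alkenyl group as the large and the CH2 group as the small substituent, the (R)-catalyst should deliver hydride to give the 4S alcohol (C3 of the target).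

Step 4
Reactants: 6 (2E,4S,6E)-4-hydroxy-3,7,11-trimethyldodeca-2,6,10-trien-1-yl acetate; 7 angelic acid
Product: 9 (2E,4S,6E)-1-acetoxy-3,7,11-trimethyldodeca-2,6,10-trien-4-yl (2Z)-2-methylbut-2-enoate, via angelic 2,4,6-trichlorobenzoic anhydride 8 (not isolated)
Conditions: 7, 2,4,6-trichlorobenzoyl chloride, Et3N, toluene, 23 °C; then 6, 80 °C
Reagents that add atoms: none
Why: Yamaguchi-type esterification through the mixed anhydride without nucleophilic catalyst should acylate the secondary alcohol with retention at C3 and without Z-to-E isomerisation of the angelate.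

Step 5
Reactants: 9 (2E,4S,6E)-1-acetoxy-3,7,11-trimethyldodeca-2,6,10-trien-4-yl (2Z)-2-methylbut-2-enoate
Product: 10 (2E,4S,6E)-1-hydroxy-3,7,11-trimethyldodeca-2,6,10-trien-4-yl (2Z)-2-methylbut-2-enoate
Conditions: K2CO3 (0.3 equiv), MeOH, 0 °C
Reagents that add atoms: none
Why: Chemoselective transesterification: the unhindered primary allylic acetate should be cleaved much faster than the hindered, conjugated secondary angelate, and the E olefin between the two oxygens rules out acyl migration.

Step 6
Reactants: 10 (2E,4S,6E)-1-hydroxy-3,7,11-trimethyldodeca-2,6,10-trien-4-yl (2Z)-2-methylbut-2-enoate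
Product: 11 (1S,3E)-1-[(2R,3R)-3-(hydroxymethyl)-2-methyloxiran-2-yl]-4,8-dimethylnona-3,7-dien-1-yl (2Z)-2-methylbut-2-enoate
Conditions: Ti(OiPr)4 (0.1 equiv), D-(−)-diisopropyl tartrate (0.12 equiv), t-BuOOH, 4 Å MS, CH2Cl2, −20 °C
Reagents that add atoms: tert-butyl hydroperoxide, CC(C)(C)OO
Why: Sharpless asymmetric epoxidation: the titanium–D-tartrate complex should deliver oxygen to the E-allylic alcohol under reagent control to give the (2R,3R)-oxirane (C4 and C5 of the target), while the isolated olefins and the angelate do not react.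

Step 7
Reactants: 11 (1S,3E)-1-[(2R,3R)-3-(hydroxymethyl)-2-methyloxiran-2-yl]-4,8-dimethylnona-3,7-dien-1-yl (2Z)-2-methylbut-2-enoate
Product: 12 (1S,3E)-7-chloro-1-[(2R,3R)-3-(hydroxymethyl)-2-methyloxiran-2-yl]-4,8-dimethylnona-3,8-dien-1-yl (2Z)-2-methylbut-2-enoate (both epimers at the chlorine-bearing carbon)
Conditions: Ca(OCl)2, CO2 (solid), CH2Cl2/H2O, 0 °C
Reagents that add atoms: calcium hypochlorite Ca(OCl)2 (source of hypochlorous acid), [Ca+2].[O-]Cl.[O-]Cl
Why: Ene-type allylic chlorination with hypochlorous acid: the most electron-rich and least hindered terminal isopropylidene olefin should react with double-bond shift to give the secondary 2-methylallyl chloride, whose new centre is of no consequence because step 9 erases it.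

Step 8
Reactants: 12 (1S,3E)-7-chloro-1-[(2R,3R)-3-(hydroxymethyl)-2-methyloxiran-2-yl]-4,8-dimethylnona-3,8-dien-1-yl (2Z)-2-methylbut-2-enoate
Product: 13 (1S,3E)-7-chloro-1-[(2R,3S)-3-formyl-2-methyloxiran-2-yl]-4,8-dimethylnona-3,8-dien-1-yl (2Z)-2-methylbut-2-enoate (both epimers at the chlorine-bearing carbon; the oxirane is unchanged in space, the descriptor changes by priority only)
Conditions: Dess–Martin periodinane, NaHCO3, CH2Cl2, 0 to 23 °C
Reagents that add atoms: none
Why: Buffered Dess–Martin oxidation should convert the epoxy alcohol into the configurationally stable alpha,beta-epoxy aldehyde without touching the allylic chloride or the oxirane.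

Step 9
Reactants: 13 (1S,3E)-7-chloro-1-[(2R,3S)-3-formyl-2-methyloxiran-2-yl]-4,8-dimethylnona-3,8-dien-1-yl (2Z)-2-methylbut-2-enoate
Product: 16 (1R,2S,4E,8R,9S,10R)-9-hydroxy-1,5-dimethyl-8-(prop-1-en-2-yl)-11-oxabicyclo[8.1.0]undec-4-en-2-yl (2Z)-2-methylbut-2-enoate, via allylpalladium chloride complex 14 (not isolated), via ethyl(allyl)zinc species 15 (not isolated)
Conditions: Pd(PPh3)4 (0.1 equiv), Et2Zn (4 equiv), THF, 23 °C, 13 added over 10 h (final 0.005 M); aq NH4Cl
Reagents that add atoms: none
Why: Oxidative addition of zerovalent palladium to the allylic chloride gives the η3-allylpalladium chloride 14 (the C–Cl centre is erased), palladium-to-zinc exchange with Et2Zn gives the nucleophilic allylzinc 15 with zinc on the primary carbon C12, and 15 adds through its gamma-carbon C7 to the C6 aldehyde in a closed six-membered zinc chair; the closest known reaction type is the palladium/diethylzinc umpolung allylation of aldehydes (the counterpart of an intramolecular Nozaki–Hiyama allylation), a type known to close ten-membered carbocycles from epoxy-farnesal allylic halides. The ten-membered ring closes in a 10-exo-trig sense at the carbonyl, and the C11=C12 bond is left exocyclic as the isopropenyl group. C6 is controlled by the adjacent oxirane carbon C5: C7 should approach anti to the C5–O bond with the zinc-bound carbonyl oxygen turned to the outside of the forming ring, that is on the Si face, which gives 6S. C7 is controlled by the chair array inside the macrocycle: the E and Z allylzinc forms interconvert by 1,3-zinc shift, and the E-configured C1=C10 olefin together with the trans-oxirane is expected to let the C8 tether reach C7 only from the side that places H6 and H7 cis, which gives 7R; this assignment rests on a model and is the main risk of the route. The step needs gamma- over alpha-attack (ten- versus twelve-membered ring), secured by zinc sitting on the unhindered primary terminus, and ring closure over oligomerisation, secured by slow addition to about 0.005 M and by the two rigid E-units that pre-fold the chain. The angelate, the oxirane and the trisubstituted olefin should be inert to Et2Zn at 23 °C.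

Step 10
Reactants: 16 (1R,2S,4E,8R,9S,10R)-9-hydroxy-1,5-dimethyl-8-(prop-1-en-2-yl)-11-oxabicyclo[8.1.0]undec-4-en-2-yl (2Z)-2-methylbut-2-enoate
Product: 17 (1R,2S,4E,8R,9S,10R)-9-hydroxy-1,5-dimethyl-8-(propan-2-yl)-11-oxabicyclo[8.1.0]undec-4-en-2-yl (2Z)-2-methylbut-2-enoate
Conditions: H2 (1 atm), RhCl(PPh3)3 (0.1 equiv), benzene, 23 °C
Reagents that add atoms: none
Why: Homogeneous hydrogenation with RhCl(PPh3)3 should reduce the unhindered 1,1-disubstituted isopropenyl olefin far faster than the trisubstituted ring olefin and the conjugated angelate (as in the selective isopropenyl reduction of carvone), and forms no stereocentre.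

Step 11
Reactants: 17 (1R,2S,4E,8R,9S,10R)-9-hydroxy-1,5-dimethyl-8-(propan-2-yl)-11-oxabicyclo[8.1.0]undec-4-en-2-yl (2Z)-2-methylbut-2-enoate
Product: 18 (1R,2S,4E,8R,9S,10R)-9-acetoxy-1,5-dimethyl-8-(propan-2-yl)-11-oxabicyclo[8.1.0]undec-4-en-2-yl (2Z)-2-methylbut-2-enoate
Conditions: Ac2O, DMAP (0.1 equiv), pyridine, CH2Cl2, 0 to 23 °C
Reagents that add atoms: acetic anhydride, CC(=O)OC(C)=O
Why: DMAP-catalysed acylation of the secondary C6 hydroxyl with retention should give the target, the angelate and oxirane being stable to pyridine at 23 °C.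

Compound list
1 | geranyl chloride, (2E)-1-chloro-3,7-dimethylocta-2,6-diene | CC(C)=CCC/C(C)=C/CCl | starting material
2 | (2E)-4-acetoxy-2-methylbut-2-enal | CC(=O)OC/C=C(\C)C=O | starting material
3 | geranylbarium chloride | CC(C)=CCC/C(C)=C/C[Ba]Cl | intermediate (not isolated)
4 | racemic (2E,6E)-4-hydroxy-3,7,11-trimethyldodeca-2,6,10-trien-1-yl acetate | CC(C)=CCC/C(C)=C/CC(O)/C(C)=C/COC(C)=O | intermediate
5 | (2E,6E)-3,7,11-trimethyl-4-oxododeca-2,6,10-trien-1-yl acetate | CC(C)=CCC/C(C)=C/CC(=O)/C(C)=C/COC(C)=O | intermediate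
6 | (2E,4S,6E)-4-hydroxy-3,7,11-trimethyldodeca-2,6,10-trien-1-yl acetate | CC(C)=CCC/C(C)=C/C[C@H](O)/C(C)=C/COC(C)=O | intermediate
7 | angelic acid, (2Z)-2-methylbut-2-enoic acid | C/C=C(/C)C(=O)O | starting material
8 | angelic 2,4,6-trichlorobenzoic anhydride | C/C=C(/C)C(=O)OC(=O)c1c(Cl)cc(Cl)cc1Cl | intermediate (not isolated)
9 | (2E,4S,6E)-1-acetoxy-3,7,11-trimethyldodeca-2,6,10-trien-4-yl (2Z)-2-methylbut-2-enoate | CC(C)=CCC/C(C)=C/C[C@H](OC(=O)/C(C)=C\C)/C(C)=C/COC(C)=O | intermediate
10 | (2E,4S,6E)-1-hydroxy-3,7,11-trimethyldodeca-2,6,10-trien-4-yl (2Z)-2-methylbut-2-enoate | CC(C)=CCC/C(C)=C/C[C@H](OC(=O)/C(C)=C\C)/C(C)=C/CO | intermediate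
11 | (1S,3E)-1-[(2R,3R)-3-(hydroxymethyl)-2-methyloxiran-2-yl]-4,8-dimethylnona-3,7-dien-1-yl (2Z)-2-methylbut-2-enoate | CC(C)=CCC/C(C)=C/C[C@H](OC(=O)/C(C)=C\C)[C@@]1(C)O[C@@H]1CO | intermediate
12 | (1S,3E)-7-chloro-1-[(2R,3R)-3-(hydroxymethyl)-2-methyloxiran-2-yl]-4,8-dimethylnona-3,8-dien-1-yl (2Z)-2-methylbut-2-enoate, both C7 epimers | C=C(C)C(Cl)CC/C(C)=C/C[C@H](OC(=O)/C(C)=C\C)[C@@]1(C)O[C@@H]1CO | intermediate
13 | (1S,3E)-7-chloro-1-[(2R,3S)-3-formyl-2-methyloxiran-2-yl]-4,8-dimethylnona-3,8-dien-1-yl (2Z)-2-methylbut-2-enoate, both C7 epimers | C=C(C)C(Cl)CC/C(C)=C/C[C@H](OC(=O)/C(C)=C\C)[C@@]1(C)O[C@@H]1C=O | intermediate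
14 | allylpalladium chloride complex of 13 (drawn as the primary sigma-allyl form, phosphines omitted) | Cl[Pd]CC(C)=CCC/C(C)=C/C[C@H](OC(=O)/C(C)=C\C)[C@@]1(C)O[C@@H]1C=O | intermediate (not isolated)
15 | ethyl(allyl)zinc species (zinc on C12, E/Z forms interconverting) | CC[Zn]CC(C)=CCC/C(C)=C/C[C@H](OC(=O)/C(C)=C\C)[C@@]1(C)O[C@@H]1C=O | intermediate (not isolated)
16 | (1R,2S,4E,8R,9S,10R)-9-hydroxy-1,5-dimethyl-8-(prop-1-en-2-yl)-11-oxabicyclo[8.1.0]undec-4-en-2-yl (2Z)-2-methylbut-2-enoate | C/C=C(/C)C(=O)O[C@H]1C/C=C(\C)CC[C@H](C(C)=C)[C@H](O)[C@H]2O[C@]12C | intermediate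
17 | (1R,2S,4E,8R,9S,10R)-9-hydroxy-1,5-dimethyl-8-(propan-2-yl)-11-oxabicyclo[8.1.0]undec-4-en-2-yl (2Z)-2-methylbut-2-enoate | C/C=C(/C)C(=O)O[C@H]1C/C=C(\C)CC[C@H](C(C)C)[C@H](O)[C@H]2O[C@]12C | intermediate
18 | (1R,2S,4E,8R,9S,10R)-9-acetoxy-1,5-dimethyl-8-(propan-2-yl)-11-oxabicyclo[8.1.0]undec-4-en-2-yl (2Z)-2-methylbut-2-enoate | C/C=C(/C)C(=O)O[C@H]1C/C=C(\C)CC[C@H](C(C)C)[C@H](OC(C)=O)[C@H]2O[C@]12C | target

Total step count: 11. Longest linear sequence: 11 steps (1 and 2 to 18).

Steps most likely to fail

1. Step 9. The equilibrating allylzinc may add to the wrong carbonyl face or deliver the H6/H7-trans relationship (poor diastereofacial control inside the macrocyclic chair), and protonation of the allylzinc or oligomerisation may outrun ring closure.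

2. Step 7. Chlorination at the internal C1=C10 olefin may compete with the terminal olefin, and aqueous hypochlorous acid may open the oxirane. The fallback uses selenium-based allylic oxidation, whose preference for the E-methyl group of a terminal isopropylidene unit is well established, and sets out from 11. SeO2 (0.3 equiv), t-BuOOH, salicylic acid, CH2Cl2, 23 °C should give the allylic diol F1. Corey–Kim chlorination (N-chlorosuccinimide, Me2S, CH2Cl2, −20 °C) should convert only the allylic hydroxyl into the primary allylic chloride F2. Dess–Martin oxidation should give the epoxy aldehyde F3, the allylic regioisomer of 13. Under the conditions of step 9, F3 ionises to the same allylpalladium complex 14 and so comes back to the route at 16.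

3. Step 1. Attack through the gamma-carbon of the allyl unit (branched adduct), loss of the 2E geometry, or addition to the acetate may erode the linear adduct. The fallback turns the polarity round (acyl-anion alkylation of a primary allylic bromide, which cannot give a branched product) and sets out from 2, with commercial geranyl bromide in place of 1. Dithioacetalisation (propane-1,3-dithiol, BF3·OEt2, CH2Cl2, −20 °C) should give the alkenyl dithiane acetate F4. Methanolysis (K2CO3, MeOH) should give the dithiane alcohol F5. The dianion (n-BuLi, 2.1 equiv, THF, −30 °C) is alkylated at the dithiane carbon with geranyl bromide to give the geranylated dithiane alcohol F6. Acetylation (Ac2O, pyridine) should give the geranylated dithiane acetate F7. Dithiane hydrolysis (MeI, CaCO3, aqueous MeCN, 40 °C) should give enone 5, where the route is rejoined before the CBS reduction.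

Further compounds
F1 | step 7 | (1S,3E,7E)-9-hydroxy-1-[(2R,3R)-3-(hydroxymethyl)-2-methyloxiran-2-yl]-4,8-dimethylnona-3,7-dien-1-yl (2Z)-2-methylbut-2-enoate | OC/C(C)=C/CC/C(C)=C/C[C@H](OC(=O)/C(C)=C\C)[C@@]1(C)O[C@@H]1CO
F2 | step 7 | (1S,3E,7E)-9-chloro-1-[(2R,3R)-3-(hydroxymethyl)-2-methyloxiran-2-yl]-4,8-dimethylnona-3,7-dien-1-yl (2Z)-2-methylbut-2-enoate | ClC/C(C)=C/CC/C(C)=C/C[C@H](OC(=O)/C(C)=C\C)[C@@]1(C)O[C@@H]1CO
F3 | step 7 | (1S,3E,7E)-9-chloro-1-[(2R,3S)-3-formyl-2-methyloxiran-2-yl]-4,8-dimethylnona-3,7-dien-1-yl (2Z)-2-methylbut-2-enoate | ClC/C(C)=C/CC/C(C)=C/C[C@H](OC(=O)/C(C)=C\C)[C@@]1(C)O[C@@H]1C=O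
F4 | step 1 | (2E)-3-(1,3-dithian-2-yl)but-2-en-1-yl acetate | CC(=O)OC/C=C(\C)C1SCCCS1
F5 | step 1 | (2E)-3-(1,3-dithian-2-yl)but-2-en-1-ol | OC/C=C(\C)C1SCCCS1
F6 | step 1 | (2E)-3-{2-[(2E)-3,7-dimethylocta-2,6-dien-1-yl]-1,3-dithian-2-yl}but-2-en-1-ol | CC(C)=CCC/C(C)=C/CC1(SCCCS1)/C(C)=C/CO
F7 | step 1 | (2E)-3-{2-[(2E)-3,7-dimethylocta-2,6-dien-1-yl]-1,3-dithian-2-yl}but-2-en-1-yl acetate | CC(C)=CCC/C(C)=C/CC1(SCCCS1)/C(C)=C/COC(C)=O
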